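The plan cuts ring C at O1–C8a and C4–C4a. This frees an enantiopure O1–C2–C3–C4 chain, a β-silyloxy ester, and ring A as the aryne C4a≡C8a. The key step exploits the phloroglucinol pattern of ring A: the C5 oxygen beside C4a polarises the aryne, so the C2 alkoxide adds at C8a and the carbanion born at C4a closes ring C on ester carbon C4, both bonds in one operation. Ring A is symmetric about its C6–C8a axis, so the precursor, a 2-silylaryl triflate already bearing the citronellal-derived chain at C6, is built without any 6- versus 8-isomer problem. C2 stems from asymmetric transfer hydrogenation.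

Key step: step 12

Remark: flavanone numbering is used (O1, C2, C3, C4, C4a, C5–C8, C8a; ring B primed; side chain doubly primed). CIP analysis of the SMILES gives (2S) and (3''S). (S)-Citronellal carries the C3'' centre with the same descriptor, and commercial material of high enantiomeric purity is assumed.

Step 1
Reactants: 1 (S)-citronellal
Product: 3 (3S)-3,7-dimethyloct-6-en-1-yne, via alkenyl nonaflate 2 (not isolated)
Conditions: n-C4F9SO2F (NfF), phosphazene base P2-Et (2.2 equiv), DMF, −10 °C to rt
Reagents that add atoms: nonafluorobutane-1-sulfonyl fluoride, FS(=O)(=O)C(F)(F)C(F)(F)C(F)(F)C(F)(F)F (its atoms stay only in intermediate 2)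
Why: One-pot alkenyl nonaflate formation and E2 elimination (dehydration of an enolisable aldehyde to a terminal alkyne): the base enolises toward C2'', NfF traps the enolate on oxygen and a second equivalent of base expels nonaflate, while the C3'' hydrogen is not acidic enough to be touched.

Step 2
Reactants: 3 (3S)-3,7-dimethyloct-6-en-1-yne
Product: 4 2-[(1E,3S)-3,7-dimethylocta-1,6-dien-1-yl]-4,4,5,5-tetramethyl-1,3,2-dioxaborolane
Conditions: HBpin, Cp2ZrHCl (10 mol %), Et3N (10 mol %), neat, 60 °C
Reagents that add atoms: pinacolborane, [H]B1OC(C)(C)C(C)(C)O1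
Why: Zirconocene-hydride-catalysed hydroboration of a terminal alkyne is a syn, anti-Markovnikov addition that should give only the (E)-alkenylboronate, and the trisubstituted C6''=C7'' alkene is too hindered to react with HBpin.

Step 3
Reactants: 5 2-iodoresorcinol
Product: 6 2-iodo-1,3-bis(methoxymethoxy)benzene
Conditions: MOMCl, iPr2NEt, CH2Cl2, 0 °C to rt
Reagents that add atoms: chloromethyl methyl ether, COCCl
Why: Standard O-alkylation of both phenols (MOM protection); the acetals later withstand organolithiums, palladium, fluoride and the aryl anion.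

Step 4
Reactants: 6 2-iodo-1,3-bis(methoxymethoxy)benzene
Product: 8 4-iodo-3,5-bis(methoxymethoxy)phenol, via arylboronate 7 (not isolated)
Conditions: [Ir(OMe)(cod)]2 (1.5 mol %), dtbpy (3 mol %), B2pin2, THF, 70 °C; then 30% H2O2, aq NaOH, 0 °C
Reagents that add atoms: bis(pinacolato)diboron, CC1(C)OB(OC1(C)C)B1OC(C)(C)C(C)(C)O1 (atoms only in 7); hydrogen peroxide, OO
Why: Sterically controlled iridium-catalysed aromatic C–H borylation takes the only C–H without an ortho neighbour (para to iodine), and peroxide oxidation of the C–B bond (1,2-aryl shift) gives the phenol oxygen that later leaves from C8a as triflate.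

Step 5
Reactants: 8 4-iodo-3,5-bis(methoxymethoxy)phenol
Product: 9 2-bromo-4-iodo-3,5-bis(methoxymethoxy)phenol
Conditions: NBS (1.0 equiv), CH2Cl2, −78 to 0 °C
Reagents that add atoms: N-bromosuccinimide, O=C1CCC(=O)N1Br
Why: Electrophilic aromatic bromination of a very electron-rich phenol; the two free positions are equivalent by symmetry, so one equivalent of NBS can give only this monobromide, whose C–Br carbon is the future C4a.

Step 6
Reactants: 9 2-bromo-4-iodo-3,5-bis(methoxymethoxy)phenol; 4 (E)-alkenylboronate
Product: 10 2-bromo-4-[(1E,3S)-3,7-dimethylocta-1,6-dien-1-yl]-3,5-bis(methoxymethoxy)phenol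
Conditions: Pd(dppf)Cl2 (5 mol %), K3PO4, THF/H2O, 45 °C
Reagents that add atoms: none
Why: Suzuki–Miyaura coupling; oxidative addition of zerovalent palladium into C–I is much faster than into C–Br, and the alkenyl group is transferred with retention of the E geometry and without touching C3''.

Step 7
Reactants: 10 2-bromo-4-alkenyl-3,5-bis(methoxymethoxy)phenol
Product: 13 4-[(1E,3S)-3,7-dimethylocta-1,6-dien-1-yl]-3,5-bis(methoxymethoxy)-2-(trimethylsilyl)phenyl triflate, via O-trimethylsilyl ether 11 (not isolated), via lithium 2-silylphenoxide 12 (not isolated)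
Conditions: HMDS, THF, 65 °C, concentrate; n-BuLi, THF, −78 °C; Tf2O, −78 °C to rt
Reagents that add atoms: hexamethyldisilazane, C[Si](C)(C)N[Si](C)(C)C; triflic anhydride, O=S(=O)(OS(=O)(=O)C(F)(F)F)C(F)(F)F
Why: Known sequence to 2-silylaryl triflates: O-silylation, Br/Li exchange, retro-Brook 1,3-shift of silicon from oxygen to the C4a carbanion, and O-triflation of the released phenoxide.

Step 8
Reactants: 14 4'-hydroxyacetophenone
Product: 15 4'-(methoxymethoxy)acetophenone
Conditions: MOMCl, iPr2NEt, CH2Cl2, 0 °C to rt
Reagents that add atoms: chloromethyl methyl ether, COCCl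
Why: MOM protection of the ring B phenol, so that all three phenols carry the same group for one final cleavage.

Step 9
Reactants: 15 4'-(methoxymethoxy)acetophenone
Product: 16 methyl 3-[4-(methoxymethoxy)phenyl]-3-oxopropanoate
Conditions: NaH (2.2 equiv), (MeO)2CO, THF, reflux; AcOH quench
Reagents that add atoms: dimethyl carbonate, COC(=O)OC
Why: Crossed Claisen condensation (C-methoxycarbonylation) of the ketone enolate with a non-enolisable carbonate, driven by deprotonation of the β-keto ester.

Step 10
Reactants: 16 methyl 3-[4-(methoxymethoxy)phenyl]-3-oxopropanoate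
Product: 17 methyl (3S)-3-hydroxy-3-[4-(methoxymethoxy)phenyl]propanoate
Conditions: RuCl[(S,S)-TsDPEN](p-cymene) (1 mol %), HCO2H–Et3N azeotrope, 30 °C
Reagents that add atoms: none
Why: Noyori–Ikariya asymmetric transfer hydrogenation; in the outer-sphere six-membered transition state the CH/π contact between the η6-cymene and the aryl ring of 16 exposes the Re face of the ketone to the (S,S)-catalyst, which sets the future C2 as (S) and leaves ester and acetal untouched.

Step 11
Reactants: 17 (S)-β-hydroxy ester
Product: 18 methyl (3S)-3-[4-(methoxymethoxy)phenyl]-3-(trimethylsilyloxy)propanoate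
Conditions: TMSCl, imidazole, CH2Cl2, 0 °C
Reagents that add atoms: chlorotrimethylsilane, C[Si](C)(C)Cl
Why: Simple O-silylation; it removes the only O–H proton from the key step and stores the alkoxide in latent form.

Step 12
Reactants: 13 2-silylaryl triflate; 18 (S)-β-silyloxy ester (1.2 equiv)
Product: 22 (2S)-6-[(1E,3S)-3,7-dimethylocta-1,6-dien-1-yl]-5,7-bis(methoxymethoxy)-2-[4-(methoxymethoxy)phenyl]chroman-4-one, via caesium alkoxide 19 (not isolated), via aryne 20 (not isolated), via aryl anion 21 (not isolated)
Conditions: 13 and 18 premixed, CsF (1.2 equiv), 18-crown-6 (1.2 equiv), THF, 0 °C to rt; AcOH quench at 0 °C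
Reagents that add atoms: none
Why: Proposed new method: fluoride strips the O-silyl group of 18 to the proton-free alkoxide 19 and the C-silyl group of 13 to aryne 20, then 19 adds at C8a, the aryl anion 21 attacks the methyl ester by addition–elimination, and the expelled methoxide is consumed by the next silyl group as Me3SiOMe, so the medium should end almost free of strong base. The closest known reaction type is the fluoride-induced annulation of arynes with methyl salicylates to xanthones (O-arylation, then acyl capture of the aryl anion), here extended from phenoxides to an aliphatic β-oxido ester, a substrate class on which it has not been shown. Ring C closes by 6-exo-trig attack of C4a on C4. No stereocentre is created: C2 keeps its configuration because the C2–O1 bond is never broken, and C3'' is remote. The regioselectivity needed (oxygen at C8a, acyl at C4a) is secured by the inductive, angle-distorting effect of the C5 alkoxy group of a 3-alkoxyaryne, which directs the nucleophile to the distal carbon and places the charge next to C5. The chemoselectivity needed (acyl capture faster than proton transfer from C3–H, retro-aldol cleavage or β-elimination) is favoured by the absence of any O–H, the low stationary concentrations of 19 and 20, and the six-membered transition state.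

Step 13
Reactants: 22 tris-MOM flavanone
Product: 24 (2S)-6-[(1E,3S)-3,7-dimethylocta-1,6-dien-1-yl]-5,7-dihydroxy-2-(4-hydroxyphenyl)chroman-4-one (CNP0150993.1), via tris(trimethylsilyl) ether 23 (not isolated)
Conditions: TMSOTf (9 equiv), 2,2'-bipyridyl (12 equiv), MeCN, 0 °C to rt; then H2O, rt
Reagents that add atoms: trimethylsilyl triflate, C[Si](C)(C)OS(=O)(=O)C(F)(F)F (atoms only in 23)
Why: Known mild cleavage of aromatic MOM ethers; the silyl triflate–bipyridyl complex exchanges each ArO–CH2OMe for ArO–SiMe3 without free acid and water then hydrolyses the aryl silyl ethers, so the electron-rich styrene, the trisubstituted alkene and the base-sensitive C2 centre should all survive.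

Compound list
1 | (S)-citronellal, (3S)-3,7-dimethyloct-6-enal | CC(C)=CCC[C@H](C)CC=O | starting material
2 | (3S)-3,7-dimethylocta-1,6-dien-1-yl nonaflate (E/Z mixture) | CC(C)=CCC[C@H](C)C=COS(=O)(=O)C(F)(F)C(F)(F)C(F)(F)C(F)(F)F | intermediate
3 | (3S)-3,7-dimethyloct-6-en-1-yne | CC(C)=CCC[C@H](C)C#C | intermediate
4 | 2-[(1E,3S)-3,7-dimethylocta-1,6-dien-1-yl]-4,4,5,5-tetramethyl-1,3,2-dioxaborolane | CC(C)=CCC[C@H](C)/C=C/B1OC(C)(C)C(C)(C)O1 | intermediate
5 | 2-iodoresorcinol | Oc1cccc(O)c1I | starting material
6 | 2-iodo-1,3-bis(methoxymethoxy)benzene | COCOc1cccc(OCOC)c1I | intermediate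
7 | 2-[4-iodo-3,5-bis(methoxymethoxy)phenyl]-4,4,5,5-tetramethyl-1,3,2-dioxaborolane | COCOc1cc(B2OC(C)(C)C(C)(C)O2)cc(OCOC)c1I | intermediate
8 | 4-iodo-3,5-bis(methoxymethoxy)phenol | COCOc1cc(O)cc(OCOC)c1I | intermediate
9 | 2-bromo-4-iodo-3,5-bis(methoxymethoxy)phenol | COCOc1cc(O)c(Br)c(OCOC)c1I | intermediate
10 | 2-bromo-4-[(1E,3S)-3,7-dimethylocta-1,6-dien-1-yl]-3,5-bis(methoxymethoxy)phenol | CC(C)=CCC[C@H](C)/C=C/c1c(OCOC)cc(O)c(Br)c1OCOC | intermediate
11 | O-trimethylsilyl ether of 10 | CC(C)=CCC[C@H](C)/C=C/c1c(OCOC)cc(O[Si](C)(C)C)c(Br)c1OCOC | intermediate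
12 | lithium 4-[(1E,3S)-3,7-dimethylocta-1,6-dien-1-yl]-3,5-bis(methoxymethoxy)-2-(trimethylsilyl)phenoxide | CC(C)=CCC[C@H](C)/C=C/c1c(OCOC)cc([O-])c([Si](C)(C)C)c1OCOC.[Li+] | intermediate
13 | 4-[(1E,3S)-3,7-dimethylocta-1,6-dien-1-yl]-3,5-bis(methoxymethoxy)-2-(trimethylsilyl)phenyl triflate | CC(C)=CCC[C@H](C)/C=C/c1c(OCOC)cc(OS(=O)(=O)C(F)(F)F)c([Si](C)(C)C)c1OCOC | intermediate
14 | 4'-hydroxyacetophenone | CC(=O)c1ccc(O)cc1 | starting material
15 | 4'-(methoxymethoxy)acetophenone | CC(=O)c1ccc(OCOC)cc1 | intermediate
16 | methyl 3-[4-(methoxymethoxy)phenyl]-3-oxopropanoate | COC(=O)CC(=O)c1ccc(OCOC)cc1 | intermediate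
17 | methyl (3S)-3-hydroxy-3-[4-(methoxymethoxy)phenyl]propanoate | COC(=O)C[C@@H](c1ccc(OCOC)cc1)O | intermediate
18 | methyl (3S)-3-[4-(methoxymethoxy)phenyl]-3-(trimethylsilyloxy)propanoate | COC(=O)C[C@@H](c1ccc(OCOC)cc1)O[Si](C)(C)C | intermediate
19 | caesium (1S)-3-methoxy-1-[4-(methoxymethoxy)phenyl]-3-oxopropan-1-olate | COC(=O)C[C@@H](c1ccc(OCOC)cc1)[O-].[Cs+] | intermediate
20 | 4-[(1E,3S)-3,7-dimethylocta-1,6-dien-1-yl]-3,5-bis(methoxymethoxy)-1,2-didehydrobenzene (aryne C4a≡C8a) | CC(C)=CCC[C@H](C)/C=C/C1=C(OCOC)C#CC=C1OCOC | intermediate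
21 | caesium aryl anion (carbanion at C4a) of the (S)-aryl ether ester | CC(C)=CCC[C@H](C)/C=C/c1c(OCOC)cc(O[C@@H](CC(=O)OC)c2ccc(OCOC)cc2)[c-]c1OCOC.[Cs+] | intermediate
22 | (2S)-6-[(1E,3S)-3,7-dimethylocta-1,6-dien-1-yl]-5,7-bis(methoxymethoxy)-2-[4-(methoxymethoxy)phenyl]chroman-4-one | CC(C)=CCC[C@H](C)/C=C/c1c(OCOC)cc2c(c1OCOC)C(=O)C[C@@H](c1ccc(OCOC)cc1)O2 | intermediate
23 | 5,7,4'-tris(trimethylsilyl) ether of the target | CC(C)=CCC[C@H](C)/C=C/c1c(O[Si](C)(C)C)cc2c(c1O[Si](C)(C)C)C(=O)C[C@@H](c1ccc(O[Si](C)(C)C)cc1)O2 | intermediate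
24 | (2S)-6-[(1E,3S)-3,7-dimethylocta-1,6-dien-1-yl]-5,7-dihydroxy-2-(4-hydroxyphenyl)chroman-4-one | CC(C)=CCC[C@H](C)/C=C/c1c(O)cc2c(c1O)C(=O)C[C@@H](c1ccc(O)cc1)O2 | target

Total step count: 13. Longest linear sequence: 7 steps (3, 4, 5, 6, 7, 12, 13).

Steps most likely to fail

Step 12 (the labelled step).
- What may go wrong:
  - The aryl anion may take a proton from C3–H instead of attacking the ester, and the aryloxide is then lost by β-elimination.
  - The naked alkoxide may undergo retro-aldol cleavage before it meets the aryne.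
  - Residual base may open ring C of the product by retro-oxa-Michael reaction, with erosion of the C2 configuration.
- Fallback with known chemistry, setting out from 10 and 16 and coming back at 22: 16 is reduced with the enantiomeric catalyst RuCl[(R,R)-TsDPEN](p-cymene) to methyl (3R)-3-hydroxy-3-[4-(methoxymethoxy)phenyl]propanoate F1. MeNHOMe·HCl and iPrMgCl turn this into the (R)-hydroxy Weinreb amide F2. Mitsunobu etherification of bromophenol 10 with F2 (PPh3, DIAD, toluene, 0 °C) forms O1–C2 with inversion and gives the (S)-aryl ether Weinreb amide F3. Parham cyclisation (n-BuLi, THF, −95 °C) then proceeds by Br/Li exchange at C4a and attack on the amide, and closes ring C to 22.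

Step 13.
- What may go wrong:
  - On hydrolysis the medium turns weakly acidic. Protonation of the C1''=C2'' styrene, activated by the freed 5- and 7-hydroxyls, could start a cation–olefin cyclisation onto C6''=C7''.
  - The silyl triflate could also enolise C4 and open ring C.
- Fallback, setting out from 22 and coming back at 24, replaces in-flask hydrolysis by a protecting-group exchange with isolation. TESOTf and 2,2'-bipyridyl in CH2Cl2, followed by NaHCO3 work-up, convert the three MOM ethers into the isolable tris(triethylsilyl) ether F4. F4 is purified and then cleaved with Et3N·3HF in THF at 0 °C, so that no acidic aqueous stage is passed.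

Step 1.
- What may go wrong:
  - Elimination of the alkenyl nonaflate may be incomplete.
  - Base-induced alkyne–allene isomerisation would erode the C3'' centre.
- Fallback, setting out from 1 and 9 and coming back at 10, makes steps 1, 2 and 6 unnecessary. 1 is condensed with TsNHNH2 in MeOH to (S)-citronellal N-tosylhydrazone F5. F5 is joined to iodide 9 by Barluenga coupling (Pd2(dba)3, XPhos, LiOtBu with one extra equivalent for the phenol, dioxane, 80 °C). The diazoalkane forms a palladium carbene, the aryl group migrates to C1'', and β-hydride elimination, possible only from C2'', gives the (E)-styrene 10.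

Further compounds
F1 | step 12 | methyl (3R)-3-hydroxy-3-[4-(methoxymethoxy)phenyl]propanoate | COC(=O)C[C@H](c1ccc(OCOC)cc1)O
F2 | step 12 | (3R)-3-hydroxy-N-methoxy-N-methyl-3-[4-(methoxymethoxy)phenyl]propanamide | CON(C)C(=O)C[C@H](c1ccc(OCOC)cc1)O
F3 | step 12 | (3S)-3-{2-bromo-4-[(1E,3S)-3,7-dimethylocta-1,6-dien-1-yl]-3,5-bis(methoxymethoxy)phenoxy}-N-methoxy-N-methyl-3-[4-(methoxymethoxy)phenyl]propanamide | CC(C)=CCC[C@H](C)/C=C/c1c(OCOC)cc(O[C@@H](CC(=O)N(C)OC)c2ccc(OCOC)cc2)c(Br)c1OCOC
F4 | step 13 | 5,7,4'-tris(triethylsilyl) ether of the target | CC(C)=CCC[C@H](C)/C=C/c1c(O[Si](CC)(CC)CC)cc2c(c1O[Si](CC)(CC)CC)C(=O)C[C@@H](c1ccc(O[Si](CC)(CC)CC)cc1)O2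
F5 | step 1 | (S)-citronellal N-tosylhydrazone | CC(C)=CCC[C@H](C)C/C=N/NS(=O)(=O)c1ccc(C)cc1
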